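Late in both earlier runs, the part of the charge not yet in chains falls by a steady fraction each hour. In these flasks an initiator starts chains and free monomer then adds to them.

| setting | ash | alder | Thursday's | Tuesday's |
|---|---|---|---|---|
| free monomer | 0.050 M | 0.20 M | 0.10 M | 0.10 M |
| initiator | 0.86 mM | 0.86 mM | 0.86 mM | 0.86 mM |
| remark | run made earlier | run made earlier |  |  |
| time |  |  | 2.0 h | 0.50 h |

| run | time / h | monomer in chains / % |
|---|---|---|
| ash | 0.200 | 3.3 |
| ash | 0.333 | 6.7 |
| ash | 0.417 | 7.5 |
| ash | 0.667 | 13.2 |
| ash | 1.00 | 21.0 |
| ash | 1.50 | 31.3 |
| ash | 2.50 | 46.5 |
| alder | 0.333 | 14.7 |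
| alder | 0.667 | 31.0 |
| alder | 1.00 | 42.3 |
| alder | 1.33 | 52.0 |
| alder | 1.50 | 57.5 |
| alder | 2.00 | 67.9 |
| alder | 2.50 | 76.7 |

(scatter of a reading: 0.5 percentage points)

From 1.00 h to 2.50 h the ash run gives a slope of 0.260 h⁻¹, and from 1.00 h to 2.50 h the alder run gives 0.605 h⁻¹. I read this steadiness as a number of chains that has stopped changing. A charge of 0.10 M lies midway between the two charges on a logarithmic scale, so I take the geometric mean, 0.396 h⁻¹, as the late slope, the fraction of what stands outside chains that enters them per hour once the chain count stands still, a pseudo-first-order constant.

* which of the two ends with the longer chains by the average number of monomer units in a chain (chains begun, living or dead) ("neither" if they lie within 10%) (Thursday's / Tuesday's / neither)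
* average number of monomer units in a chain (chains begun, living or dead) at the end, Thursday's
* average number of monomer units in a chain (chains begun, living or dead) at the end, Tuesday's

I must decide whether to leave this charge for 2.0 h or stop it at 0.50 h. Run back, the straight lines of the earlier runs reach zero after a mean delay of 0.0916 h, which I read as the time the chains take to start. The delay is 4.58% of Thursday's time but 18.3% of Tuesday's. It ends well before Tuesday's stop, so I give both flasks the same chain count, and their lengths stand as their monomer in chains. I reckon that at 53.1% of the charge for Thursday's and 14.9% for Tuesday's, a ratio of 3.55. I would leave the flask the full time. The readings do not show the count, so I commit to this ratio and not to lengths.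

The forecast says Thursday's, with 150 against 44, a ratio of 3.41, slightly below mine. Its ground is “Chains are fixed early, so length follows conversion”.

The flask gives Thursday's, with 157 against 44.8, a ratio of 3.50.

    free monomer + initiator → living end + monomer in chains (k = 0.520 M⁻¹ min⁻¹)
    free monomer + living end → monomer in chains + living end, rate k2*[living end]*[free monomer] (k = 21.0 M⁻¹ min⁻¹)
    initiator → spent initiator (k = 0.0730 min⁻¹)
    free monomer → uncatalysed product (k = 4.10 × 10⁻⁴ min⁻¹)

In Tuesday's flask the initiator has a half-life of 0.16 h by its loss to spent initiator alone, shorter than the run's 0.50 h, and 2.6% of its charge remains at the end, with living end at 3.42 × 10⁻⁴ M against 3.50 × 10⁻⁴ M at the end of Thursday's. With the late slope and the delay, Tuesday's length scales to 117 for the same charge left until 80 min, and that flask stands at 116.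

The readings are simulated for an exercise; the scatter is artificial.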